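(The readings were computed for an exercise; noise was put on by code.)

**The question.** Which flask ends with more product, and what would turn the order round?

- the flask that ends with the higher amount of product, in percent of the starting material charged, or "neither" when 2 percentage points or less lies between them (Thursday's / Wednesday's / neither)
- final product, as a percentage of the starting material charged, in Thursday's
- final product, as a percentage of the starting material charged, in Wednesday's

all flasks: starting material 0.020 M
- zeta: partner 0.026 M; free catalyst 13 µM; run made earlier
- alpha: partner 0.026 M; free catalyst 25 µM; run made earlier
- Thursday's: partner 0.0260 M; free catalyst 25 µM; time 25 h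
- Wednesday's: partner 0.0260 M; free catalyst 40 µM; time 8.0 h

| run | time / h | product / % | starting material / % |
|---|---|---|---|
| zeta | 0.500 | 2.6 | 97.8 |
| zeta | 1.33 | 2.8 | 95.6 |
| zeta | 2.50 | 4.9 | 91.4 |
| zeta | 4.00 | 4.8 | 89.6 |
| alpha | 0.500 | 2.7 | 97.4 |
| alpha | 1.33 | 1.8 | 92.8 |
| alpha | 2.50 | 5.1 | 88.4 |
| alpha | 4.00 | 10.5 | 79.3 |

(scatter of a reading: 1 percentage point)

- in percentages every species weighs as the starting material in it: one idle adduct counts as two
- for product the idle adduct is counted in
- steps under discussion: catalyst intermediate C -> free catalyst + product; starting material + product <-> idle adduct; catalyst intermediate A <-> by-product + catalyst intermediate B; partner + free catalyst <-> catalyst intermediate A; starting material + catalyst intermediate B <-> catalyst intermediate C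
- in an amount of product, one idle adduct counts as one product

**Turned round.** For Wednesday's to win, its larger catalyst charge would have to outweigh Thursday's longer time. So you compare catalyst-time: catalyst charge times hours, in units of the alpha run at its last reading. The zeta run's last reading stands at 0.520, Wednesday's at 3.20, Thursday's at 6.25.

**The reading.** Take minus the logarithm of the fraction of starting material left at the last reading, and divide by catalyst-time. The zeta run gives 0.211 and the alpha run 0.232, which agree within the scatter. Pooled, this logarithmic loss of starting material per unit of catalyst-time is 0.225.

**The balance.** Starting material is the limiting reagent, at 0.020 M against 0.0260 M of partner. One product costs one starting material, and an idle adduct costs a second. In the alpha run, product at the last reading is about half of the loss, so I take that share.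

**My reckoning.** Wednesday's then gives 25.6 % and Thursday's 37.7 %. On this reckoning the opposite outcome needs Wednesday's catalyst-time to pass Thursday's, yet Thursday's holds twice as much. My gap of 12 percentage points is wider than the margin.

**The forecast.** It also names Thursday's, with 52 % (42 % to 68 %) for Thursday's and 31 % (25 % to 36 %) for Wednesday's. Its words: “Beyond that, progress relies on slow adduct release”. My figures lie lower in both flasks.

**The result.** Thursday's ends higher: Thursday's gives 41.4 %, Wednesday's 26.9 %.

    catalyst intermediate C → free catalyst + product (k = 1.90 min⁻¹)
    starting material + product ⇌ idle adduct, settled at all times (K = 647 L mol⁻¹)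
    catalyst intermediate A ⇌ by-product + catalyst intermediate B (K = 0.0480 M, k = 3.26 min⁻¹)
    partner + free catalyst ⇌ catalyst intermediate A (K = 65.0 L mol⁻¹, k = 117 L mol⁻¹ min⁻¹)
    starting material + catalyst intermediate B ⇌ catalyst intermediate C (K = 76.3 L mol⁻¹, k = 47.8 L mol⁻¹ min⁻¹)

**Same clock.** Thursday's ended 11 points under the forecast and 3.7 points over my figure. Wednesday's flask read at 2.0 h stands at catalyst-time 0.800, which gives 83.5 % starting material and 8.24 % product; that flask holds 84.3 % and 8.17 %. In Wednesday's at 8.00 h, partner, free catalyst and catalyst intermediate A relax with a half-life of 0.165 min, far shorter than the partner's 14 h by that forward step taken by itself. At 3.43 h in Wednesday's, catalyst intermediate B is made 1.00 times as fast as it is used up, each step taken net.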